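**Plan**
- Retrosynthetic cuts: (a) the enone Cα=Cβ bond (aldol condensation) gives chromene aldehyde 6 and methyl ketone 13; (b) the tertiary hydroxyl of 13 is taken back to an isopropenyl group (11); (c) the dihydrofuran ring of 11 is cut at both C3a–C3 and O1–C2 (benzofuran numbering), giving iodoketone 8 and isoprene 9.
- Enabling feature: in the dihydrofuran ring, C3a lies between the two oxygen-bearing carbons C4 and C7a, so it can carry a halide flanked by two phenols. C2 becomes an allylic ether carbon once its 2-hydroxypropan-2-yl group is read as a hydrated isopropenyl group, so C3, C2 and the side chain are the five carbons of isoprene. The C4 hydroxyl is hydrogen-bonded to the C5 carbonyl, leaving only the C7a oxygen free to close the ring.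
- Forward order: the chromene ring is made first (steps 1–2), then the arene is iodinated (step 3), then the dihydrofuran ring is closed last by an enantioselective palladium-catalysed (3+2) heteroannulation with isoprene (step 4). Markovnikov hydration (step 5) and aldol condensation (step 6) finish the chain.
- Stereochemistry: the only stereocentre, C2 (R), is set in step 4 by the chiral ligand on palladium. The E enone arises under thermodynamic control in step 6. No protecting groups are used.

Key step: step 4

Assumption: the ligand antipode that gives the R configuration at C2 with simple 2-halophenols and isoprene is taken to give the same sense with 8; if the sense proves opposite, the enantiomeric ligand is used.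

**Step 1**
Reactants: 1 4-hydroxybenzaldehyde; 2 3-chloro-3-methylbut-1-yne
Product: 3 4-[(2-methylbut-3-yn-2-yl)oxy]benzaldehyde
Conditions: K2CO3, KI (cat.), CuI (cat.), DMF, 65 °C
Reagents that add atoms: none
Why: Copper-assisted O-alkylation of the phenoxide by the tertiary propargylic chloride is the standard entry to aryl 1,1-dimethylpropargyl ethers, and the non-enolisable aldehyde is inert to carbonate.

**Step 2**
Reactants: 3 4-[(2-methylbut-3-yn-2-yl)oxy]benzaldehyde
Product: 6 2,2-dimethyl-2H-chromene-6-carbaldehyde, via allenylphenol 4 (not isolated), via quinone methide 5 (not isolated)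
Conditions: PhNEt2, 190 °C
Reagents that add atoms: none
Why: The aryl propargyl ether Claisen rearrangement, followed by a 1,5-hydrogen shift and 6π oxa-electrocyclisation, is the classical chromene synthesis, and the two equivalent ortho positions can give only one product.

**Step 3**
Reactants: 7 1-(2,4-dihydroxyphenyl)ethan-1-one
Product: 8 1-(2,4-dihydroxy-3-iodophenyl)ethan-1-one
Conditions: I2 (0.4 equiv), HIO3 (0.2 equiv), EtOH/H2O, 35–40 °C
Reagents that add atoms: iodine, II; iodic acid, O[I](=O)=O
Why: Electrophilic aromatic iodination with iodic acid as the iodide-recycling oxidant should favour C3, the position between the two hydroxyls, because of bond fixation in the chelated 2-hydroxyaryl ketone, and limiting the iodine to one equivalent of iodine atoms suppresses 3,5-diiodination.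

**Step 4**
Reactants: 8 1-(2,4-dihydroxy-3-iodophenyl)ethan-1-one; 9 isoprene (2-methylbuta-1,3-diene)
Product: 11 1-[(2R)-4-hydroxy-2-(prop-1-en-2-yl)-2,3-dihydro-1-benzofuran-5-yl]ethan-1-one, via allylpalladium iodide 10 (not isolated)
Conditions: Pd2(dba)3·CHCl3 (cat.), chiral sulfinamide–monophosphine ligand of the TY-Phos type (antipode giving R), PhONa (1.3 equiv), isoprene (excess), CH2Cl2, 40 °C, sealed tube
Reagents that add atoms: none
Why: Zerovalent palladium inserts into the C–I bond of 8, the arylpalladium adds syn to the unsubstituted vinyl terminus of isoprene (Heck-type insertion) to give the 2-methyl-substituted allylpalladium 10, and the sodium 4-phenoxide captures its internal terminus (Tsuji–Trost etherification), so that one operation forms the C3a–C3 and O1–C2 bonds as a formal (3+2) annulation. The closest known reaction type is the Larock heteroannulation of 2-halophenols with 1,3-dienes in its enantioselective Heck/Tsuji–Trost form. The dihydrofuran ring closes by 5-exo attack of oxygen on the allyl terminus, the seven-membered alternative through the CH2 terminus being disfavoured. C2 is set under ligand control: the two diastereomeric allyl complexes interconvert by π–σ–π isomerisation through the CH2 terminus, and the chiral ligand selects the one that undergoes C–O bond formation to give R. The step needs insertion at the monosubstituted rather than the 1,1-disubstituted alkene of isoprene, which sterics secure, and closure through the 4-oxygen rather than the 2-oxygen, which is secured because the 2-hydroxyl is hydrogen-bonded to the acetyl carbonyl, far less acidic and not deprotonated by PhONa, as in the selective 4-O-alkylation of this ketone. β-Hydride elimination to an aryl diene should be held back because the allyl complex is trapped intramolecularly.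

**Step 5**
Reactants: 11 1-[(2R)-4-hydroxy-2-(prop-1-en-2-yl)-2,3-dihydro-1-benzofuran-5-yl]ethan-1-one
Product: 13 1-[(2R)-4-hydroxy-2-(2-hydroxypropan-2-yl)-2,3-dihydro-1-benzofuran-5-yl]ethan-1-one, via hydroperoxide 12 (not isolated)
Conditions: Co(acac)2 (cat.), PhSiH3, O2 (1 atm), THF, rt
Reagents that add atoms: dioxygen, O=O
Why: In this Mukaiyama hydration a cobalt hydride transfers a hydrogen atom to the CH2 terminus of the 1,1-disubstituted alkene, the tertiary radical is trapped by O2 and the peroxide is reduced in situ by the silane, which should give the Markovnikov tertiary alcohol without touching C2, the aryl ketone or the chelated phenol.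

**Step 6**
Reactants: 13 1-[(2R)-4-hydroxy-2-(2-hydroxypropan-2-yl)-2,3-dihydro-1-benzofuran-5-yl]ethan-1-one; 6 2,2-dimethyl-2H-chromene-6-carbaldehyde
Product: 15 (2E)-3-(2,2-dimethyl-2H-chromen-6-yl)-1-[(2R)-4-hydroxy-2-(2-hydroxypropan-2-yl)-2,3-dihydro-1-benzofuran-5-yl]prop-2-en-1-one, via aldol adduct 14 (not isolated)
Conditions: KOH, EtOH, 0 °C to rt; then aq. HCl to pH 5, 0 °C
Reagents that add atoms: none
Why: In this Claisen–Schmidt condensation the enolate of the methyl ketone adds to the non-enolisable aldehyde and E1cB dehydration should give the E enone under thermodynamic control, while the chromene, the tertiary alcohol and the remote C2 stereocentre are stable to hydroxide and the phenoxide form disfavours flavanone closure.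

**Compound list**
1 | 4-hydroxybenzaldehyde | O=Cc1ccc(O)cc1 | starting material
2 | 3-chloro-3-methylbut-1-yne | CC(C)(Cl)C#C | starting material
3 | 4-[(2-methylbut-3-yn-2-yl)oxy]benzaldehyde | CC(C)(C#C)Oc1ccc(C=O)cc1 | intermediate
4 | 4-hydroxy-3-(3-methylbuta-1,2-dien-1-yl)benzaldehyde (allenylphenol, not isolated) | CC(C)=C=Cc1cc(C=O)ccc1O | intermediate
5 | 3-(3-methylbut-2-en-1-ylidene)-4-oxocyclohexa-1,5-diene-1-carbaldehyde (ortho-quinone methide, not isolated) | CC(C)=CC=C1C=C(C=O)C=CC1=O | intermediate
6 | 2,2-dimethyl-2H-chromene-6-carbaldehyde | CC1(C)C=Cc2cc(C=O)ccc2O1 | intermediate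
7 | 1-(2,4-dihydroxyphenyl)ethan-1-one | CC(=O)c1ccc(O)cc1O | starting material
8 | 1-(2,4-dihydroxy-3-iodophenyl)ethan-1-one | CC(=O)c1ccc(O)c(I)c1O | intermediate
9 | isoprene (2-methylbuta-1,3-diene) | CC(=C)C=C | starting material
10 | allylpalladium iodide from addition of the arylpalladium of 8 to isoprene (drawn in its η1 form, ancillary phosphine omitted, not isolated) | CC(=O)c1ccc(O)c(CC([Pd]I)C(C)=C)c1O | intermediate
11 | 1-[(2R)-4-hydroxy-2-(prop-1-en-2-yl)-2,3-dihydro-1-benzofuran-5-yl]ethan-1-one | CC(=O)c1ccc2c(c1O)C[C@H](C(C)=C)O2 | intermediate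
12 | 1-[(2R)-2-(2-hydroperoxypropan-2-yl)-4-hydroxy-2,3-dihydro-1-benzofuran-5-yl]ethan-1-one (not isolated) | CC(=O)c1ccc2c(c1O)C[C@H](C(C)(C)OO)O2 | intermediate
13 | 1-[(2R)-4-hydroxy-2-(2-hydroxypropan-2-yl)-2,3-dihydro-1-benzofuran-5-yl]ethan-1-one | CC(=O)c1ccc2c(c1O)C[C@H](C(C)(C)O)O2 | intermediate
14 | 3-(2,2-dimethyl-2H-chromen-6-yl)-3-hydroxy-1-[(2R)-4-hydroxy-2-(2-hydroxypropan-2-yl)-2,3-dihydro-1-benzofuran-5-yl]propan-1-one (both carbinol epimers, not isolated) | CC1(C)C=Cc2cc(C(O)CC(=O)c3ccc4c(c3O)C[C@H](C(C)(C)O)O4)ccc2O1 | intermediate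
15 | (2E)-3-(2,2-dimethyl-2H-chromen-6-yl)-1-[(2R)-4-hydroxy-2-(2-hydroxypropan-2-yl)-2,3-dihydro-1-benzofuran-5-yl]prop-2-en-1-one | CC1(C)C=Cc2cc(/C=C/C(=O)c3ccc4c(c3O)C[C@H](C(C)(C)O)O4)ccc2O1 | target

**Step count and risks**
Total steps: 6. Longest linear sequence: 4 steps (7 → 8 → 11 → 13 → 15); the aldehyde branch (1 → 3 → 6) joins in step 6.

Steps most likely to fail:

1. Step 4. Oxidative addition at the doubly ortho-substituted iodide may be slow, β-hydride elimination may divert the allyl complex to a diene, or the chelated hydroxyl may erode enantiocontrol. The fallback closes the ring by epoxide opening instead; it sets out from 7 and comes back to the route at 13, bypassing steps 3 to 5. Compound 7 is O-alkylated at its non-chelated 4-hydroxyl with 2 (K2CO3, KI, CuI cat., DMF, 65 °C) to give 1-[2-hydroxy-4-(2-methylbut-3-yn-2-yloxy)phenyl]ethan-1-one F1. Semi-hydrogenation (H2, Pd/CaCO3 poisoned with Pb(OAc)2, quinoline, EtOAc) should give 1-[2-hydroxy-4-(2-methylbut-3-en-2-yloxy)phenyl]ethan-1-one F2. Aromatic Claisen rearrangement (PhNEt2, 180 °C), directed to the position between the oxygens by the chelated ketone, should give 1-[2,4-dihydroxy-3-(3-methylbut-2-en-1-yl)phenyl]ethan-1-one F3. Selective silylation of the free 4-hydroxyl (TBSCl, imidazole, DMF) gives 1-[4-(tert-butyldimethylsilyloxy)-2-hydroxy-3-(3-methylbut-2-en-1-yl)phenyl]ethan-1-one F4. Shi epoxidation (KHSO5 as the triple salt 2KHSO5·KHSO4·K2SO4, K2CO3 buffer, MeCN/dimethoxymethane/H2O, 0 °C) with the ketone antipode that furnishes the S epoxide, expected to be the enantiomer of the D-fructose-derived ketone, should give 1-[4-(tert-butyldimethylsilyloxy)-3-{[(2S)-3,3-dimethyloxiran-2-yl]methyl}-2-hydroxyphenyl]ethan-1-one F5. TBAF in THF then frees the phenoxide, which should open the epoxide by 5-exo-tet attack with inversion at the secondary carbon to give 13 with the R configuration.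

2. Step 5. The 2-hydroxyaryl ketone may sequester the cobalt catalyst, the alkene may be reduced to isopropyl instead of hydrated, or the β-aryloxy radical may fragment. The fallback is ionic Markovnikov hydration; it sets out from 11 and comes back at 13. Hg(OAc)2 in THF/H2O at rt should give 1-[(2R)-2-[1-(acetoxymercurio)-2-hydroxypropan-2-yl]-4-hydroxy-2,3-dihydro-1-benzofuran-5-yl]ethan-1-one F6. Brief treatment with NaBH4 in aq. NaOH at 0 °C replaces mercury by hydrogen to give 13; the ketone, present as its unreactive chelated phenoxide, should survive the short exposure.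

3. Step 6. The 2'-hydroxychalcone may close to the flavanone by intramolecular oxa-Michael addition during reaction or work-up, or condensation of the doubly deprotonated ketone with the electron-rich aldehyde may stall. The fallback masks the phenol; it sets out from 13 and comes back at 15. NaH (1 equiv) and MOMCl in DMF at 0 °C should etherify the phenol selectively to give 1-[(2R)-2-(2-hydroxypropan-2-yl)-4-(methoxymethoxy)-2,3-dihydro-1-benzofuran-5-yl]ethan-1-one F7. Condensation with 6 (KOH, EtOH, rt) gives (2E)-3-(2,2-dimethyl-2H-chromen-6-yl)-1-[(2R)-2-(2-hydroxypropan-2-yl)-4-(methoxymethoxy)-2,3-dihydro-1-benzofuran-5-yl]prop-2-en-1-one F8, which cannot cyclise. Mild acid (aq. HCl, MeOH, 40 °C) then removes the chelation-labilised acetal to give 15.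

**Further compounds**
F1 | step 4 | 1-[2-hydroxy-4-(2-methylbut-3-yn-2-yloxy)phenyl]ethan-1-one | CC(=O)c1ccc(OC(C)(C)C#C)cc1O
F2 | step 4 | 1-[2-hydroxy-4-(2-methylbut-3-en-2-yloxy)phenyl]ethan-1-one | CC(=O)c1ccc(OC(C)(C)C=C)cc1O
F3 | step 4 | 1-[2,4-dihydroxy-3-(3-methylbut-2-en-1-yl)phenyl]ethan-1-one | CC(=O)c1ccc(O)c(CC=C(C)C)c1O
F4 | step 4 | 1-[4-(tert-butyldimethylsilyloxy)-2-hydroxy-3-(3-methylbut-2-en-1-yl)phenyl]ethan-1-one | CC(=O)c1ccc(O[Si](C)(C)C(C)(C)C)c(CC=C(C)C)c1O
F5 | step 4 | 1-[4-(tert-butyldimethylsilyloxy)-3-{[(2S)-3,3-dimethyloxiran-2-yl]methyl}-2-hydroxyphenyl]ethan-1-one | CC(=O)c1ccc(O[Si](C)(C)C(C)(C)C)c(C[C@@H]2OC2(C)C)c1O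
F6 | step 5 | 1-[(2R)-2-[1-(acetoxymercurio)-2-hydroxypropan-2-yl]-4-hydroxy-2,3-dihydro-1-benzofuran-5-yl]ethan-1-one (both carbinol epimers) | CC(=O)c1ccc2c(c1O)C[C@H](C(C)(O)C[Hg]OC(C)=O)O2
F7 | step 6 | 1-[(2R)-2-(2-hydroxypropan-2-yl)-4-(methoxymethoxy)-2,3-dihydro-1-benzofuran-5-yl]ethan-1-one | CC(=O)c1ccc2c(c1OCOC)C[C@H](C(C)(C)O)O2
F8 | step 6 | (2E)-3-(2,2-dimethyl-2H-chromen-6-yl)-1-[(2R)-2-(2-hydroxypropan-2-yl)-4-(methoxymethoxy)-2,3-dihydro-1-benzofuran-5-yl]prop-2-en-1-one | CC1(C)C=Cc2cc(/C=C/C(=O)c3ccc4c(c3OCOC)C[C@H](C(C)(C)O)O4)ccc2O1
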